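**Retrosynthetic overview**

1. The strategy rests on one feature: C2' of the N-methylpiperidine ring (N1', C2'–C6') is bonded to C6 of ring A, between the two phenol carbons C5 and C7 and para to C8a, which carries the ring C oxygen O1. A symmetric 2-arylpyridine in which only the para oxygen is protected differently therefore fixes the C6 (not C8) position and lets C2' be set by hydrogenating a flat pyridinium ring.
2. Disconnections, backwards: MOM removal; C2–aryl bond (ring B) by palladium-catalysed asymmetric conjugate addition to a 6-substituted chromone; ring C by enaminone closure onto the one free phenol; acetyl group by directed lithiation; piperidine from an N-benzylpyridinium salt by iridium-catalysed asymmetric hydrogenation; aryl–pyridyl bond by Negishi coupling.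
3. Ring order: ring A is bought as the arene, the pyridine ring is attached and saturated to the piperidine, ring C is closed next, and ring B is attached last.

Key step: step 6

Remark 1: the para oxygen of ring A is installed by C–H borylation and oxidation of 2-bromo-1,3-dimethoxybenzene; a peracid (Baeyer-Villiger) route from 4-bromo-3,5-dimethoxybenzaldehyde is avoided because an aryl group with no ortho or para donor should lose to hydride migration and give the benzoic acid.
Remark 2: in the acid steps the basic nitrogen is present as an ammonium salt and is returned to the free base on bicarbonate work-up; only the salts on which a step depends (12, 25, 26) are numbered.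
Remark 3: in step 6 the ligand enantiomer that gives the drawn configuration would be chosen in a pilot run. The ligand enantiomer named in step 13 is predicted from close analogies; the sense would be confirmed in a pilot run and the antipodal ligand used if needed.

**Route**

Step 1
Reactants: 1 2-bromo-1,3-dimethoxybenzene
Product: 2 2-(4-bromo-3,5-dimethoxyphenyl)-4,4,5,5-tetramethyl-1,3,2-dioxaborolane
Conditions: [Ir(cod)OMe]2 (1.5 mol%), 4,4'-di-tert-butyl-2,2'-bipyridine (3 mol%), B2pin2 (1.0 equiv), THF, 80 °C
Reagents that add atoms: bis(pinacolato)diboron, CC1(C)OB(OC1(C)C)B1OC(C)(C)C(C)(C)O1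
Why: Iridium-catalysed aromatic C–H borylation is governed by sterics and should occur only at C5, the one C–H with no ortho substituent (meta to both methoxy groups, para to bromine), with the C–Br bond left intact.

Step 2
Reactants: 2 2-(4-bromo-3,5-dimethoxyphenyl)-4,4,5,5-tetramethyl-1,3,2-dioxaborolane
Product: 3 4-bromo-3,5-dimethoxyphenol
Conditions: KHSO5 (aqueous 2KHSO5·KHSO4·K2SO4), acetone, 0 °C to rt, short contact time
Reagents that add atoms: potassium peroxymonosulfate, [K+].[O-]S(=O)(=O)OO
Why: Oxidative ipso-hydroxylation of an arylboronate (peroxide adds to boron, the aryl group migrates from boron to oxygen, the borate hydrolyses) should give the phenol whose oxygen becomes O1 of the flavanone.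

Step 3
Reactants: 3 4-bromo-3,5-dimethoxyphenol
Product: 4 2-bromo-1,3-dimethoxy-5-(methoxymethoxy)benzene
Conditions: NaH (1.2 equiv), MOMCl (1.2 equiv), THF/DMF, 0 °C to rt
Reagents that add atoms: chloromethyl methyl ether, COCCl
Why: Williamson-type O-alkylation of the sodium phenoxide gives a MOM ether that marks the para oxygen as the only acid-labile one and later serves as a directing group for lithiation.

Step 4
Reactants: 4 2-bromo-1,3-dimethoxy-5-(methoxymethoxy)benzene; 5 2-bromopyridine
Product: 8 2-[2,6-dimethoxy-4-(methoxymethoxy)phenyl]pyridine, via aryllithium 6 (not isolated), via arylzinc chloride 7 (not isolated)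
Conditions: n-BuLi (1.05 equiv), THF, −78 °C; ZnCl2 (1.1 equiv, THF), −78 °C to rt; then 5 (0.9 equiv), Pd2(dba)3 (2 mol%), SPhos (8 mol%), THF, 65 °C
Reagents that add atoms: none
Why: Bromine–lithium exchange at −78 °C outruns ortho-lithiation and gives an aryllithium held between two methoxy groups, which after transmetalation to zinc undergoes Negishi coupling under a bulky biarylphosphine suited to di-ortho-substituted arylzinc reagents, the pyridine being used as the electrophile so that no unstable 2-pyridyl nucleophile is needed.

Step 5
Reactants: 8 2-[2,6-dimethoxy-4-(methoxymethoxy)phenyl]pyridine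
Product: 9 1-benzyl-2-[2,6-dimethoxy-4-(methoxymethoxy)phenyl]pyridinium bromide
Conditions: BnBr (3 equiv, acid-free), MeCN, 80 °C; trituration with Et2O
Reagents that add atoms: benzyl bromide, BrCc1ccccc1
Why: Menshutkin N-alkylation should proceed because the aryl ring is twisted out of the pyridine plane and leaves the in-plane nitrogen lone pair accessible, and the neutral medium spares the MOM ether.

Step 6
Reactants: 9 1-benzyl-2-[2,6-dimethoxy-4-(methoxymethoxy)phenyl]pyridinium bromide
Product: 13 (R)-1-benzyl-2-[2,6-dimethoxy-4-(methoxymethoxy)phenyl]piperidine, via tetrahydropyridine enamine 10 (not isolated), via cyclic iminium bromide 11 (not isolated), via piperidinium bromide 12 (not isolated)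
Conditions: [Ir(cod)Cl]2 (1 mol%), SynPhos (2.2 mol%, whichever enantiomer gives the (R) product), H2 (40 bar), PhMe/CH2Cl2 1:1, 30 °C; then aq. Na2CO3
Reagents that add atoms: none
Why: This is the iridium-catalysed asymmetric hydrogenation of an N-benzyl-2-arylpyridinium bromide, a known reaction class for 2-aryl salts. An iridium hydride formed from H2 transfers hydride to the activated pyridinium ring, further hydride transfer and protonation lead to enamine 10, the HBr carried by the system protonates 10 at C3' to iminium bromide 11, and a last hydride transfer to C2' of 11 gives salt 12, so that three H2 are consumed and five C–H bonds form at C2'–C6'. No ring is closed; the existing six-membered pyridinium ring is saturated in place. The C2' stereocenter is set only by the chiral bisphosphine on iridium, which must tell the two faces of the C2'=N bond of 11 apart by distinguishing the bulky aryl group, twisted by its two ortho methoxy groups, from the N-benzyl flank. The step needs enantioface selectivity and chemoselectivity, and 9 suits both: it has no stereocenter, ketone, alkene or carbon-bound halide, the benzyl group activates the ring, the product stays as hydrobromide 12 so the amine cannot poison the catalyst, and the non-protic medium keeps the MOM ether intact. The twist of the electron-rich aryl group makes 11 resemble a 2-alkyl iminium ion, a class these catalysts also reduce well.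

Step 7
Reactants: 13 (R)-1-benzyl-2-[2,6-dimethoxy-4-(methoxymethoxy)phenyl]piperidine
Product: 15 (R)-2-[2,6-dimethoxy-4-(methoxymethoxy)phenyl]-1-methylpiperidine, via secondary piperidine 14 (not isolated)
Conditions: H2 (1–3 bar), 10% Pd/C, 37% aq. CH2O (3 equiv), MeOH, rt
Reagents that add atoms: formaldehyde, C=O
Why: Hydrogenolysis of the unhindered N-benzyl group followed in the same pot by reductive amination of the freed secondary amine with formaldehyde should give the N-methyl compound, while the ring C2'–N bond, shielded by two ortho methoxy groups, and the C2' stereocenter are not touched.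

Step 8
Reactants: 15 (R)-2-[2,6-dimethoxy-4-(methoxymethoxy)phenyl]-1-methylpiperidine; 16 N-methoxy-N-methylacetamide
Product: 18 1-[2,4-dimethoxy-6-(methoxymethoxy)-3-[(R)-1-methylpiperidin-2-yl]phenyl]ethanone, via aryllithium 17 (not isolated)
Conditions: n-BuLi (1.2 equiv), TMEDA (1.2 equiv), THF, 0 °C; then 16 (1.5 equiv), −78 to 0 °C; H2O quench
Reagents that add atoms: none
Why: Directed ortho-metalation takes place at the C–H flanked by OMOM and OMe (the two such positions are equivalent by rotation about the aryl–C2' bond), and acylation by the Weinreb amide stops at the ketone because the chelated tetrahedral adduct survives until work-up.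

Step 9
Reactants: 18 1-[2,4-dimethoxy-6-(methoxymethoxy)-3-[(R)-1-methylpiperidin-2-yl]phenyl]ethanone
Product: 19 1-[6-hydroxy-2,4-dimethoxy-3-[(R)-1-methylpiperidin-2-yl]phenyl]ethanone
Conditions: HCl (1.25 M in MeOH), rt; then aq. NaHCO3
Reagents that add atoms: none
Why: Acid-catalysed acetal exchange with methanol removes the MOM group and leaves the methyl ethers, so that only the oxygen para to the piperidine becomes a free phenol.

Step 10
Reactants: 19 1-[6-hydroxy-2,4-dimethoxy-3-[(R)-1-methylpiperidin-2-yl]phenyl]ethanone
Product: 21 5,7-dimethoxy-6-[(R)-1-methylpiperidin-2-yl]chromen-4-one, via enaminone 20 (not isolated)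
Conditions: Me2NCH(OMe)2 (3 equiv), PhMe, 95 °C; evaporate; conc. HCl, CH2Cl2, rt to 40 °C; then aq. NaHCO3
Reagents that add atoms: N,N-dimethylformamide dimethyl acetal, COC(OC)N(C)C
Why: Condensation of the methyl ketone with the amide acetal gives the enaminone, and acid-induced addition–elimination of the single free phenol with loss of dimethylamine closes ring C, which fixes the piperidine at C6 because no other oxygen can cyclise.

Step 11
Reactants: 21 5,7-dimethoxy-6-[(R)-1-methylpiperidin-2-yl]chromen-4-one
Product: 22 5,7-dihydroxy-6-[(R)-1-methylpiperidin-2-yl]chromen-4-one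
Conditions: BBr3 (6 equiv), CH2Cl2, −78 °C to rt; ice/H2O; aq. NaHCO3 to pH 7–8
Reagents that add atoms: none
Why: Lewis acid cleavage of both aryl methyl ethers by BBr3 (excess to cover the amine and the carbonyl) is done on the chromone, where C2 is not yet a stereocenter and where both phenol oxygens are conjugated to the C4 carbonyl, which should suppress quinone methide ionisation of the C2'–N bond.

Step 12
Reactants: 22 5,7-dihydroxy-6-[(R)-1-methylpiperidin-2-yl]chromen-4-one
Product: 23 5,7-bis(methoxymethoxy)-6-[(R)-1-methylpiperidin-2-yl]chromen-4-one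
Conditions: NaH (2.5 equiv), DMF, 0 °C; MOMCl (2.4 equiv), 0 °C to rt; aq. NaHCO3
Reagents that add atoms: chloromethyl methyl ether, COCCl
Why: O-Alkylation of the bis-phenoxide (NaH in DMF breaks the hydrogen bond of the 5-OH to the carbonyl) installs acid-labile ethers, and any N-methoxymethylammonium ion formed at the tertiary amine is itself a MOM donor toward phenoxide and should be returned to the amine.

Step 13
Reactants: 23 5,7-bis(methoxymethoxy)-6-[(R)-1-methylpiperidin-2-yl]chromen-4-one; 24 4-(methoxymethoxy)phenylboronic acid
Product: 27 (2S)-5,7-bis(methoxymethoxy)-2-[4-(methoxymethoxy)phenyl]-6-[(R)-1-methylpiperidin-2-yl]chroman-4-one, via chromone trifluoroacetate salt 25 (not isolated), via flavanone trifluoroacetate salt 26 (not isolated)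
Conditions: CF3CO2H (1.05 equiv), ClCH2CH2Cl, rt; then 24 (2.5 equiv), Pd(OCOCF3)2 (10 mol%), (R)-t-BuPyOx (12 mol%), NH4PF6 (30 mol%), H2O (5 equiv), 60 °C; aq. NaHCO3
Reagents that add atoms: none
Why: Palladium-catalysed asymmetric conjugate addition of an arylboronic acid to a chromone (transmetalation to a cationic divalent palladium aryl, enantioselective insertion of the C2=C3 bond, protonolysis of the palladium enolate by water) sets C2 as (S) under control of the pyridine-oxazoline ligand, C2' being too remote to interfere and the amine being held as its ammonium salt so it cannot bind palladium; (R)-t-BuPyOx is the enantiomer expected, by the facial model for cyclic enones, to give 2S.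

Step 14
Reactants: 27 (2S)-5,7-bis(methoxymethoxy)-2-[4-(methoxymethoxy)phenyl]-6-[(R)-1-methylpiperidin-2-yl]chroman-4-one
Product: 28 (2S)-5,7-dihydroxy-2-(4-hydroxyphenyl)-6-[(R)-1-methylpiperidin-2-yl]chroman-4-one
Conditions: HCl (2 M in MeOH), rt (not above 35 °C); then aq. NaHCO3 to pH 7–8
Reagents that add atoms: none
Why: Acid-catalysed acetal exchange removes all three MOM ethers without base, so the base-labile flavanone center C2 is not opened, and the low temperature should keep the benzylic C2'–N bond from ionising.

**Compound list**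

1 | 2-bromo-1,3-dimethoxybenzene | COc1cccc(OC)c1Br | starting material
2 | 2-(4-bromo-3,5-dimethoxyphenyl)-4,4,5,5-tetramethyl-1,3,2-dioxaborolane | COc1cc(cc(OC)c1Br)B1OC(C)(C)C(C)(C)O1 | intermediate
3 | 4-bromo-3,5-dimethoxyphenol | COc1cc(O)cc(OC)c1Br | intermediate
4 | 2-bromo-1,3-dimethoxy-5-(methoxymethoxy)benzene | COCOc1cc(OC)c(Br)c(OC)c1 | intermediate
5 | 2-bromopyridine | Brc1ccccn1 | starting material
6 | [2,6-dimethoxy-4-(methoxymethoxy)phenyl]lithium | [Li]c1c(OC)cc(OCOC)cc1OC | intermediate
7 | [2,6-dimethoxy-4-(methoxymethoxy)phenyl]zinc chloride | Cl[Zn]c1c(OC)cc(OCOC)cc1OC | intermediate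
8 | 2-[2,6-dimethoxy-4-(methoxymethoxy)phenyl]pyridine | COCOc1cc(OC)c(-c2ccccn2)c(OC)c1 | intermediate
9 | 1-benzyl-2-[2,6-dimethoxy-4-(methoxymethoxy)phenyl]pyridinium bromide | COCOc1cc(OC)c(-c2cccc[n+]2Cc2ccccc2)c(OC)c1.[Br-] | intermediate
10 | 1-benzyl-6-[2,6-dimethoxy-4-(methoxymethoxy)phenyl]-1,2,3,4-tetrahydropyridine | COCOc1cc(OC)c(C2=CCCCN2Cc2ccccc2)c(OC)c1 | intermediate
11 | 1-benzyl-6-[2,6-dimethoxy-4-(methoxymethoxy)phenyl]-2,3,4,5-tetrahydropyridin-1-ium bromide | COCOc1cc(OC)c(C2=[N+](Cc3ccccc3)CCCC2)c(OC)c1.[Br-] | intermediate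
12 | (R)-1-benzyl-2-[2,6-dimethoxy-4-(methoxymethoxy)phenyl]piperidinium bromide | c1ccccc1C[NH+]1CCCC[C@@H]1c1c(OC)cc(OCOC)cc1OC.[Br-] | intermediate
13 | (R)-1-benzyl-2-[2,6-dimethoxy-4-(methoxymethoxy)phenyl]piperidine | c1ccccc1CN1CCCC[C@@H]1c1c(OC)cc(OCOC)cc1OC | intermediate
14 | (R)-2-[2,6-dimethoxy-4-(methoxymethoxy)phenyl]piperidine | N1CCCC[C@@H]1c1c(OC)cc(OCOC)cc1OC | intermediate
15 | (R)-2-[2,6-dimethoxy-4-(methoxymethoxy)phenyl]-1-methylpiperidine | CN1CCCC[C@@H]1c1c(OC)cc(OCOC)cc1OC | intermediate
16 | N-methoxy-N-methylacetamide | CC(=O)N(C)OC | starting material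
17 | [2,4-dimethoxy-6-(methoxymethoxy)-3-[(R)-1-methylpiperidin-2-yl]phenyl]lithium | CN1CCCC[C@@H]1c1c(OC)cc(OCOC)c([Li])c1OC | intermediate
18 | 1-[2,4-dimethoxy-6-(methoxymethoxy)-3-[(R)-1-methylpiperidin-2-yl]phenyl]ethanone | CN1CCCC[C@@H]1c1c(OC)cc(OCOC)c(C(C)=O)c1OC | intermediate
19 | 1-[6-hydroxy-2,4-dimethoxy-3-[(R)-1-methylpiperidin-2-yl]phenyl]ethanone | CN1CCCC[C@@H]1c1c(OC)cc(O)c(C(C)=O)c1OC | intermediate
20 | (E)-3-(dimethylamino)-1-[6-hydroxy-2,4-dimethoxy-3-[(R)-1-methylpiperidin-2-yl]phenyl]prop-2-en-1-one | CN1CCCC[C@@H]1c1c(OC)cc(O)c(C(=O)/C=C/N(C)C)c1OC | intermediate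
21 | 5,7-dimethoxy-6-[(R)-1-methylpiperidin-2-yl]chromen-4-one | CN1CCCC[C@@H]1c1c(OC)cc2occc(=O)c2c1OC | intermediate
22 | 5,7-dihydroxy-6-[(R)-1-methylpiperidin-2-yl]chromen-4-one | CN1CCCC[C@@H]1c1c(O)cc2occc(=O)c2c1O | intermediate
23 | 5,7-bis(methoxymethoxy)-6-[(R)-1-methylpiperidin-2-yl]chromen-4-one | CN1CCCC[C@@H]1c1c(OCOC)cc2occc(=O)c2c1OCOC | intermediate
24 | 4-(methoxymethoxy)phenylboronic acid | COCOc1ccc(B(O)O)cc1 | starting material
25 | (R)-2-[5,7-bis(methoxymethoxy)-4-oxochromen-6-yl]-1-methylpiperidinium trifluoroacetate | C[NH+]1CCCC[C@@H]1c1c(OCOC)cc2occc(=O)c2c1OCOC.[O-]C(=O)C(F)(F)F | intermediate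
26 | (R)-2-[(2S)-5,7-bis(methoxymethoxy)-2-[4-(methoxymethoxy)phenyl]-4-oxochroman-6-yl]-1-methylpiperidinium trifluoroacetate | C[NH+]1CCCC[C@@H]1c1c(OCOC)cc2c(c1OCOC)C(=O)C[C@@H](c1ccc(OCOC)cc1)O2.[O-]C(=O)C(F)(F)F | intermediate
27 | (2S)-5,7-bis(methoxymethoxy)-2-[4-(methoxymethoxy)phenyl]-6-[(R)-1-methylpiperidin-2-yl]chroman-4-one | CN1CCCC[C@@H]1c1c(OCOC)cc2c(c1OCOC)C(=O)C[C@@H](c1ccc(OCOC)cc1)O2 | intermediate
28 | (2S)-5,7-dihydroxy-2-(4-hydroxyphenyl)-6-[(R)-1-methylpiperidin-2-yl]chroman-4-one | CN1CCCC[C@@H]1c1c(O)cc2c(c1O)C(=O)C[C@@H](c1ccc(O)cc1)O2 | target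

**Totals**

Total step count: 14.
Longest linear sequence: 14 steps (1 to 28); 5, 16 and 24 are bought and enter in steps 4, 8 and 13.

**Steps most likely to fail**

Step 6. Hydrogen uptake may stall, or the hydride transfer to the iminium ion may discriminate its two faces poorly, because both ortho positions of the aryl group are substituted. Fallback, setting out from 9 and returning at 13: pyridinium bromide 9 would be hydrogenated without a chiral ligand over PtO2 (H2, 4 bar, MeOH, rt) and neutralised with aq. Na2CO3 to give racemic 1-benzyl-2-[2,6-dimethoxy-4-(methoxymethoxy)phenyl]piperidine F1. Its enantiomers would then be separated by preparative chromatography on a polysaccharide chiral stationary phase (supercritical CO2/MeOH with a little Et2NH), the (R)-enantiomer being 13.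

Step 13. The palladium catalyst may be deactivated by traces of free amine, the electron-rich boronic acid may protodeboronate faster than it transmetalates, or the peri 5-OMOM group may erode facial selectivity. Fallback, setting out from 23 and returning at 27: chromone 23 would be treated with 4-(methoxymethoxy)phenylmagnesium bromide F2 (made from commercial 1-bromo-4-(methoxymethoxy)benzene and Mg in THF) and catalytic CuBr·SMe2 in THF at −40 °C, then quenched with aq. NH4Cl. This copper-mediated conjugate addition has no chiral control element and should give 27 together with the (2R)-epimer of 27 F3. The two are diastereomers because C2' is already fixed, and would be separated by chromatography or preparative HPLC; 27 then goes on to step 14.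

Step 8. The hindered aryllithium may deprotonate the acetyl group of the Weinreb amide instead of adding to it, so that 15 is returned after work-up. Fallback, setting out from 15 and returning at 19: the MOM ether of 15 would be removed first (HCl, MeOH, rt, then NaHCO3) to give 3,5-dimethoxy-4-[(R)-1-methylpiperidin-2-yl]phenol F4. This would be O-acetylated (Ac2O, pyridine) to 3,5-dimethoxy-4-[(R)-1-methylpiperidin-2-yl]phenyl acetate F5 and submitted to a Fries rearrangement (BF3·OEt2, AcOH, 80 °C). The only free ring positions are the two equivalent ones ortho to the oxygen, so the acetyl group can only arrive where the lithiation would have placed it, and 19 results directly.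

**Further compounds**

F1 | step 6 | racemic 1-benzyl-2-[2,6-dimethoxy-4-(methoxymethoxy)phenyl]piperidine | COCOc1cc(OC)c(C2CCCCN2Cc2ccccc2)c(OC)c1
F2 | step 13 | 4-(methoxymethoxy)phenylmagnesium bromide | COCOc1ccc([Mg]Br)cc1
F3 | step 13 | (2R)-5,7-bis(methoxymethoxy)-2-[4-(methoxymethoxy)phenyl]-6-[(R)-1-methylpiperidin-2-yl]chroman-4-one | CN1CCCC[C@@H]1c1c(OCOC)cc2c(c1OCOC)C(=O)C[C@H](c1ccc(OCOC)cc1)O2
F4 | step 8 | 3,5-dimethoxy-4-[(R)-1-methylpiperidin-2-yl]phenol | CN1CCCC[C@@H]1c1c(OC)cc(O)cc1OC
F5 | step 8 | 3,5-dimethoxy-4-[(R)-1-methylpiperidin-2-yl]phenyl acetate | CN1CCCC[C@@H]1c1c(OC)cc(OC(C)=O)cc1OC
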